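The data were computed with constants of no real substance.

Time is the first thing to read in the west flask: at 15.0 min its substrate reads 1.1% and its target 19.8%, and at 120 min target reads 18.1%, a difference of 1.7 percentage points against a scatter of 1 point.

| setting | west | south-west | flask |
|---|---|---|---|
| substrate | 0.010 M | 0.0050 M | 0.010 M |
| temperature | 100 °C | 85 °C | 100 °C |
| remark | the very flask that is asked about, followed so far | run made earlier |  |
| time |  |  | 2.5 h |

- west (time / min: target / %, substrate / %): 15.0: 19.8, 1.1; 30.0: 18.7, 1.0; 50.0: 20.2, 0; 60.0: 20.0, 0.4; 80.0: 16.9, 0.1; 90.0: 19.1, 0.2; 120: 18.1, 0.1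
- south-west (time / min: target / %, substrate / %): 0.500: 12.9, 13.7; 0.833: 19.9, 2.3; 1.33: 24.1, 0; 2.00: 23.8, 0; 3.00: 21.4, 0.7; 4.00: 17.8, 0; 6.00: 14.2, 0

(readings scatter by 1 percentage point)

But the south-west flask, colder and with half the charge, loses target after its substrate reads 0%: 24.1% at 1.33 min, 14.2% at 6.00 min. So target passes into something unseen, and the flat west stretch reads as a balance with that unseen pool, a quasi-equilibrium.

The mean of the 7 west target readings is 19.0%, and that is the plateau share: target as a fraction of the charge still in the flask, in whatever form.

- Wednesday's: at 2.5 h raise the temperature by 10 K, then wait 2.5 h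
- Sunday's: at 2.5 h add substrate, 50.0% of the amount charged, then wait 2.5 h
- Friday's: at 2.5 h take out 90% of the target then present, then wait 2.5 h
- Tuesday's: change nothing and wait 2.5 h more

- target that was removed still counts
- additions bring no volume worth counting

- target, in percent of the substrate first charged, at 2.5 h
- the remedy with the largest gain of target, or "none" below 2 percentage points (Wednesday's / Sunday's / Friday's / Tuesday's / none)
- target present, with what was taken out counted in, in percent of the substrate first charged, after Sunday's
- target present, with what was taken out counted in, in percent of the substrate first charged, after Tuesday's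

The reckoning here freezes that share. Now and after Tuesday's, the flask holds 19.0%. Sunday's enlarges the charge, giving 28.5%. Friday's takes out 90% of the target, and the rest of the flask returns to the share, giving 32.8% with the removed part counted, more than Sunday's. Wednesday's has no share read at its temperature, so it stays unreckoned.

The forecast gives 18.5% now, 27.5% after Sunday's, below the figure here, 18% after Tuesday's and Friday's as best, holding that “the west plateau looks like a reached equilibrium”.

The flask gives 17.5% at 2.5 h, 15.7% after Tuesday's and 24.5% after Sunday's, with Friday's best at a gain of 11 points.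

    substrate → intermediate (k = 0.210 s⁻¹, Ea = 86.0 kJ mol⁻¹)
    intermediate ⇌ target (K = 14.0, k = 0.0360 s⁻¹, Ea = 99.0 kJ mol⁻¹, ΔH = −73.0 kJ mol⁻¹)
    intermediate ⇌ isomer of the product A (K = 50.0, k = 0.00130 s⁻¹, Ea = 111 kJ mol⁻¹, ΔH = 10.0 kJ mol⁻¹)
    target ⇌ isomer of the product B (K = 3.70, k = 0.0850 s⁻¹, Ea = 107 kJ mol⁻¹, ΔH = −51.0 kJ mol⁻¹)
    (constants at 100 °C)

Target and isomer of the product B relax with a half-life of 0.107 min, far shorter than 2.5 h, yet target in the flask still sinks from 17.5% to 15.7% after Tuesday's. So the plateau share has an age. Tuesday's flask holds 15.7%; a portion of substrate aged 2.5 h stands at 17.5% of its own amount, and with 50.0% added the two sum to 24.4% for Sunday's flask. The same sum with three times the dose gives a gain of 24 points; that flask gains 25 points.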